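Everything rests on cutting ring A of the naphthazarin (C5–C8 plus C4a and C8a), a benzene ring that carries only the two peri hydroxyls, at C4a–C5 and C8–C8a. One Diels–Alder reaction makes both bonds, closes ring A and installs both oxygens. Its partners are a 1,4-bis(silyloxy)cyclohexa-1,3-diene and the unsubstituted double bond of an R-configured benzoquinone, which already holds C1' and the prenyl chain as a silyl ether. The CH2CH2 bridge of the adduct forbids β-elimination of either oxygen and later leaves as ethylene. Enolisation, oxidation, cycloreversion and desilylation give shikonin, whose C1' hydroxyl is finally acylated with (Z)-5-methylhexa-3,5-dienoic acid, made separately.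

Key step: step 6

Remark: C1' of the target reads as R (shikonin series) and the C3=C4 alkene of the acyl group as Z; the Re-face induction of the R-configured phosphoric acid catalyst in step 1 is assumed from simple benzaldehydes, and its enantiomer would be used if the ortho-methoxy group reversed it.

Step 1
Reactants: 1 2,5-dimethoxybenzaldehyde; 2 allylboronic acid pinacol ester
Product: 4 (R)-1-(2,5-dimethoxyphenyl)but-3-en-1-ol, via pinacol borate 3 (not isolated)
Conditions: (R)-3,3'-bis(2,4,6-triisopropylphenyl)-1,1'-binaphthalene-2,2'-diyl hydrogen phosphate (5 mol %), toluene, −30 °C; aq. NaHCO3 work-up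
Reagents that add atoms: none
Why: Chiral-phosphoric-acid-catalysed allylboration runs through a closed chair (Zimmerman–Traxler) transition state in which the catalyst hydrogen-bonds to a boronate oxygen and to the formyl hydrogen, so the allyl group should reach the Re face of 1 and set C1' as R, while the allyl-then-prenyl plan avoids the γ-attack (reverse prenylation) that a prenylboron reagent would give.

Step 2
Reactants: 4 (R)-1-(2,5-dimethoxyphenyl)but-3-en-1-ol
Product: 5 (R)-tert-butyl[1-(2,5-dimethoxyphenyl)but-3-enyloxy]dimethylsilane
Conditions: TBSCl, imidazole, DMF, rt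
Reagents that add atoms: tert-butyldimethylsilyl chloride (TBSCl), CC(C)(C)[Si](C)(C)Cl
Why: Imidazole-promoted O-silylation leaves the C1'–O bond and thus the R configuration untouched, and a silyl ether is preferred to an ester because the hydroquinone passed in step 7 would expel a carboxylate from C1' through an ortho-quinone methide whereas a silanolate is a poor leaving group.

Step 3
Reactants: 5 (R)-tert-butyl[1-(2,5-dimethoxyphenyl)but-3-enyloxy]dimethylsilane; 6 2-methylbut-2-ene
Product: 7 (R)-tert-butyl[1-(2,5-dimethoxyphenyl)-4-methylpent-3-enyloxy]dimethylsilane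
Conditions: second-generation Grubbs catalyst (H2IMes)(PCy3)Cl2Ru=CHPh (3 mol %), 6 as solvent, 40 °C, sealed tube
Reagents that add atoms: none
Why: Olefin cross-metathesis of a monosubstituted alkene with excess 2-methylbut-2-ene is an established way to turn an allyl into a prenyl group, since the ruthenium alkylidene swaps =CH2 for =C(CH3)2, propene escapes and the trisubstituted product no longer reacts.

Step 4
Reactants: 7 (R)-tert-butyl[1-(2,5-dimethoxyphenyl)-4-methylpent-3-enyloxy]dimethylsilane
Product: 8 (R)-2-[1-(tert-butyldimethylsilyloxy)-4-methylpent-3-enyl]-1,4-benzoquinone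
Conditions: (NH4)2Ce(NO3)6 (2.3 equiv), MeCN/H2O, 0 °C, short contact; used promptly
Reagents that add atoms: water, O
Why: Oxidative demethylation of a 1,4-dimethoxybenzene by two single-electron transfers to tetravalent cerium, with addition of water at the two ipso carbons and loss of methanol, gives the p-quinone, and the short contact at 0 °C should spare the secondary silyl ether and the trisubstituted alkene, both of which are harder to oxidise than the arene.

Step 5
Reactants: 9 cyclohexane-1,4-dione
Product: 11 1,4-bis(tert-butyldimethylsilyloxy)cyclohexa-1,3-diene, via mono silyl enol ether 10 (not isolated)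
Conditions: TBSOTf (2.2 equiv), Et3N (3 equiv), CH2Cl2, 0 °C to rt
Reagents that add atoms: tert-butyldimethylsilyl trifluoromethanesulfonate (TBSOTf), CC(C)(C)[Si](C)(C)OS(=O)(=O)C(F)(F)F
Why: Soft enolisation with a silyl triflate and an amine silylates both ketones, the second deprotonation in 10 should take the CH2 that is at once α to the carbonyl and allylic and so give the conjugated 1,3-diene (any unconjugated 1,4-diene isomer is inert in step 6 and can be carried along), and the bulky silyl group is chosen so that the bridgehead ethers of 12 to 14 outlast base, Ag2O and heat, a free bridgehead alkoxide being prone to retro-aldol ring cleavage.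

Step 6
Reactants: 8 (R)-2-[1-(tert-butyldimethylsilyloxy)-4-methylpent-3-enyl]-1,4-benzoquinone; 11 1,4-bis(tert-butyldimethylsilyloxy)cyclohexa-1,3-diene
Product: 12 endo 4a,8a-cis cycloadduct 5,8-bis(tert-butyldimethylsilyloxy)-2-[(R)-1-(tert-butyldimethylsilyloxy)-4-methylpent-3-enyl]-4a,5,8,8a-tetrahydro-5,8-ethanonaphthalene-1,4-dione (two quinone-face diastereomers expected; one drawn)
Conditions: 11 (1.5 equiv), toluene, rt to 50 °C, argon, dark
Reagents that add atoms: none
Why: Concerted, suprafacial–suprafacial, normal-electron-demand Diels–Alder cycloaddition of the donor-raised HOMO of 11 with the LUMO of 8, the closest known reaction type being the addition of oxygenated or 1,4-dialkylated cyclohexa-1,3-dienes to p-benzoquinones that opens an Alder–Rickert sequence. Ring A (C4a, C5, C6, C7, C8, C8a) is closed by an intermolecular [4+2] annulation in which C4a–C5 and C8–C8a form together, while the CH2CH2 unit already present in 11 ends up as the ethano bridge of a bicyclo[2.2.2]oct-2-ene. C4a and C8a become cis because both bonds are made to one face of the cis ring alkene of 8, C5 and C8 are fixed relative to each other by the locked s-cis geometry of the cyclic diene, and their relation to C4a and C8a follows from the endo transition state, in which the quinone carbonyls lie under C2 and C3 of the diene (future C6 and C7). The distant C1' centre should exert little control over which quinone face is attacked, so two endo diastereomers are expected, which does no harm since steps 7 and 8 flatten all four new centres. The selectivity that matters is the choice between the two quinone double bonds: the branched silyloxyalkyl group makes C2=C3 trisubstituted, more electron-rich and screened, so a diene that has to create two fully substituted carbons should attack only the unsubstituted C5=C6 bond of 8 (future C4a and C8a), and the constitutional symmetry of 11 leaves no regiochemical issue. Lewis acids are left out to avoid Mukaiyama–Michael addition, and mild heating in the dark under argon limits hydrogen transfer from 11 to 8.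

Step 7
Reactants: 12 endo cycloadduct
Product: 14 5,8-bis(tert-butyldimethylsilyloxy)-2-[(R)-1-(tert-butyldimethylsilyloxy)-4-methylpent-3-enyl]-5,8-dihydro-5,8-ethanonaphthalene-1,4-dione (two bridge diastereomers; one drawn), via bridged hydroquinone 13 (not isolated)
Conditions: Et3N (0.5 equiv), CH2Cl2, rt; then Ag2O, Na2SO4, rt, filtration through Celite
Reagents that add atoms: none
Why: Amine-catalysed double enolisation aromatises the ene-dione ring of the Diels–Alder adduct to hydroquinone 13, which Ag2O oxidises to the quinone under neutral conditions, and E1cB loss of the β-silyloxy groups cannot compete because it would place a double bond at a bridgehead of the bicyclo[2.2.2]octene (Bredt's rule).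

Step 8
Reactants: 14 ethano-bridged quinone
Product: 15 5,8-bis(tert-butyldimethylsilyloxy)-2-[(R)-1-(tert-butyldimethylsilyloxy)-4-methylpent-3-enyl]-1,4-naphthoquinone
Conditions: degassed xylenes, 130–140 °C, argon, dark
Reagents that add atoms: none
Why: Retro-Diels–Alder reaction (the second half of an Alder–Rickert sequence): the bicyclo[2.2.2]octa-2,5-diene loses ethylene irreversibly in a concerted [4+2] cycloreversion that is driven by the aromaticity gained in ring A and eased by the push–pull pairing of the bridgehead oxygen donors with the quinone acceptor, and since C5 and C8 become sp2 both diastereomers of 14 should converge on one compound.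

Step 9
Reactants: 15 tris-silylated naphthoquinone
Product: 16 shikonin, (R)-5,8-dihydroxy-2-(1-hydroxy-4-methylpent-3-enyl)-1,4-naphthoquinone
Conditions: HF·pyridine, pyridine, THF, 0 °C to rt
Reagents that add atoms: none
Why: Fluoride-mediated Si–O cleavage driven by the strong Si–F bond removes the two aryl silyl ethers quickly and the secondary one more slowly, and the pyridine-buffered medium together with the electron-poor quinone next to C1' should prevent ionisation of the C1'–O bond, so the R configuration is kept and cyclisation of the alcohol onto the prenyl alkene is avoided.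

Step 10
Reactants: 17 but-3-yn-1-ol; 18 2-bromopropene
Product: 19 5-methylhex-5-en-3-yn-1-ol
Conditions: PdCl2(PPh3)2 (2 mol %), CuI (4 mol %), Et3N, THF, rt, closed flask
Reagents that add atoms: none
Why: Sonogashira coupling (oxidative addition of the alkenyl bromide to zerovalent palladium, transmetallation from the copper acetylide, reductive elimination) joins C4 and C5 of the future acid and tolerates the free primary alcohol.

Step 11
Reactants: 19 5-methylhex-5-en-3-yn-1-ol
Product: 20 (Z)-5-methylhexa-3,5-dien-1-ol
Conditions: Zn dust (pre-activated with Cu(OAc)2, then AgNO3, and washed), MeOH/H2O 1:1, 40 °C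
Reagents that add atoms: none
Why: Semireduction of a conjugated enyne on copper- and silver-activated zinc in a protic medium delivers both hydrogens to the same side of the alkyne and so sets the Z alkene, and unlike catalytic hydrogenation it does not touch the 1,1-disubstituted alkene or reduce the diene further.

Step 12
Reactants: 20 (Z)-5-methylhexa-3,5-dien-1-ol
Product: 22 (Z)-5-methylhexa-3,5-dienoic acid, via Z-dienal 21 (not isolated)
Conditions: 2,2,6,6-tetramethylpiperidin-1-oxyl (0.2 equiv), PhI(OAc)2 (2.2 equiv), MeCN/H2O 1:1, 0 °C to rt; used promptly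
Reagents that add atoms: water, O
Why: Oxoammonium-catalysed oxidation with PhI(OAc)2 as terminal oxidant takes the primary alcohol through aldehyde 21 and its hydrate to the acid in one flask, and the nearly neutral, metal-free medium should oxidise 21 faster than its skipped Z-diene can slip into conjugation.

Step 13
Reactants: 16 shikonin; 22 (Z)-5-methylhexa-3,5-dienoic acid
Product: 23 target, (R)-1-(5,8-dihydroxy-1,4-dioxo-1,4-dihydronaphthalen-2-yl)-4-methylpent-3-enyl (Z)-5-methylhexa-3,5-dienoate
Conditions: 22 (1.3 equiv), N,N'-dicyclohexylcarbodiimide (DCC, 1.3 equiv), 4-(dimethylamino)pyridine (0.1 equiv), CH2Cl2, −10 to 0 °C, dark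
Reagents that add atoms: none
Why: Steglich esterification acylates only the C1' alcohol because the two peri hydroxyls are tied up in strong hydrogen bonds to the quinone carbonyls (the basis of the known side-chain acylations of shikonin), the C1'–O bond is not broken so R is retained, and low temperature with only catalytic 4-(dimethylamino)pyridine limits deprotonation of the doubly activated C2 methylene of the activated acid and thus keeps the Z-3,5-diene in place.

Compound list
1 | 2,5-dimethoxybenzaldehyde | COc1ccc(OC)c(C=O)c1 | starting material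
2 | allylboronic acid pinacol ester | C=CCB1OC(C)(C)C(C)(C)O1 | starting material
3 | (R)-2-[1-(2,5-dimethoxyphenyl)but-3-enyloxy]-4,4,5,5-tetramethyl-1,3,2-dioxaborolane | CC1(C)OB(O[C@H](CC=C)c2cc(OC)ccc2OC)OC1(C)C | intermediate
4 | (R)-1-(2,5-dimethoxyphenyl)but-3-en-1-ol | O[C@H](CC=C)c1cc(OC)ccc1OC | intermediate
5 | (R)-tert-butyl[1-(2,5-dimethoxyphenyl)but-3-enyloxy]dimethylsilane | CC(C)(C)[Si](C)(C)O[C@H](CC=C)c1cc(OC)ccc1OC | intermediate
6 | 2-methylbut-2-ene | CC=C(C)C | starting material
7 | (R)-tert-butyl[1-(2,5-dimethoxyphenyl)-4-methylpent-3-enyloxy]dimethylsilane | CC(C)(C)[Si](C)(C)O[C@H](CC=C(C)C)c1cc(OC)ccc1OC | intermediate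
8 | (R)-2-[1-(tert-butyldimethylsilyloxy)-4-methylpent-3-enyl]-1,4-benzoquinone | CC(C)(C)[Si](C)(C)O[C@H](CC=C(C)C)C1=CC(=O)C=CC1=O | intermediate
9 | cyclohexane-1,4-dione | O=C1CCC(=O)CC1 | starting material
10 | 4-(tert-butyldimethylsilyloxy)cyclohex-3-en-1-one | CC(C)(C)[Si](C)(C)OC1=CCC(=O)CC1 | intermediate
11 | 1,4-bis(tert-butyldimethylsilyloxy)cyclohexa-1,3-diene | CC(C)(C)[Si](C)(C)OC1=CC=C(O[Si](C)(C)C(C)(C)C)CC1 | intermediate
12 | endo, cis-fused Diels–Alder adduct (one of two facial diastereomers) | CC(C)(C)[Si](C)(C)O[C@]12C=C[C@](O[Si](C)(C)C(C)(C)C)(CC1)[C@H]1C(=O)C=C([C@@H](CC=C(C)C)O[Si](C)(C)C(C)(C)C)C(=O)[C@@H]21 | intermediate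
13 | ethano-bridged hydroquinone (5,8-dihydro-5,8-ethanonaphthalene-1,4-diol, one of two diastereomers) | CC(C)(C)[Si](C)(C)O[C@]12C=C[C@](O[Si](C)(C)C(C)(C)C)(CC1)c1c(O)cc([C@@H](CC=C(C)C)O[Si](C)(C)C(C)(C)C)c(O)c21 | intermediate
14 | ethano-bridged quinone (5,8-dihydro-5,8-ethanonaphthalene-1,4-dione, one of two diastereomers) | CC(C)(C)[Si](C)(C)O[C@]12C=C[C@](O[Si](C)(C)C(C)(C)C)(CC1)C1=C2C(=O)C([C@@H](CC=C(C)C)O[Si](C)(C)C(C)(C)C)=CC1=O | intermediate
15 | 5,8-bis(tert-butyldimethylsilyloxy)-2-[(R)-1-(tert-butyldimethylsilyloxy)-4-methylpent-3-enyl]-1,4-naphthoquinone | CC(C)(C)[Si](C)(C)O[C@H](CC=C(C)C)C1=CC(=O)c2c(O[Si](C)(C)C(C)(C)C)ccc(O[Si](C)(C)C(C)(C)C)c2C1=O | intermediate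
16 | shikonin, (R)-5,8-dihydroxy-2-(1-hydroxy-4-methylpent-3-enyl)-1,4-naphthoquinone | O[C@H](CC=C(C)C)C1=CC(=O)c2c(O)ccc(O)c2C1=O | intermediate
17 | but-3-yn-1-ol | C#CCCO | starting material
18 | 2-bromopropene | C=C(C)Br | starting material
19 | 5-methylhex-5-en-3-yn-1-ol | C=C(C)C#CCCO | intermediate
20 | (Z)-5-methylhexa-3,5-dien-1-ol | C=C(C)/C=C\CCO | intermediate
21 | (Z)-5-methylhexa-3,5-dienal | C=C(C)/C=C\CC=O | intermediate
22 | (Z)-5-methylhexa-3,5-dienoic acid | C=C(C)/C=C\CC(=O)O | intermediate
23 | (R)-1-(5,8-dihydroxy-1,4-dioxo-1,4-dihydronaphthalen-2-yl)-4-methylpent-3-enyl (Z)-5-methylhexa-3,5-dienoate | C=C(C)/C=C\CC(=O)O[C@H](CC=C(C)C)C1=CC(=O)c2c(O)ccc(O)c2C1=O | target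

Total step count: 13. Longest linear sequence: 9 steps (1, 2, 3, 4, 6, 7, 8, 9, 13).

Steps most likely to fail

**Step 6.**
- **Risk:** Hydrogen transfer from the cyclohexadiene to the quinone would aromatise the diene and reduce the dienophile. Conjugate addition with silyl transfer could take the place of ring closure. Bond formation at two fully substituted diene termini could also be slow.
- **Fallback:** It sets out from 8 and comes back at 16. Succinic anhydride is bis-silylated (TMSOTf, Et3N) to 2,5-bis(trimethylsilyloxy)furan F1. This diene has the same 1,4-dioxygenation pattern but no ring hydrogens to give away. Its cycloaddition to the free double bond of 8 should give the oxygen-bridged cycloadduct F2. The bridge of F2 is a double silyl ketal. It should collapse on mild acidic work-up and tautomerise directly, at the naphthazarin oxidation level, to (R)-1'-O-(tert-butyldimethylsilyl)shikonin F3. HF·pyridine as in step 9 then gives 16, so oxidation and heating are no longer needed.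

**Step 8.**
- **Risk:** Cycloreversion may be too slow at temperatures the quinone tolerates. A thermal hydrogen shift from C1' to the neighbouring quinone oxygen (quinone methide formation) would erode the C1' configuration or start an internal redox reaction.
- **Fallback:** It sets out from 12 and comes back at 15, with ethylene extruded at the arene level, where no oxidising or tautomerisable carbonyl is present. Enolisation of 12 in the presence of TMSCl and Et3N should give the ethano-bridged 1,4-bis(trimethylsilyloxy)arene F4. F4 can be heated harder (o-dichlorobenzene, about 180 °C) to give the 1,4-bis(trimethylsilyloxy)-5,8-bis(tert-butyldimethylsilyloxy)naphthalene F5. Selective methanolysis of the two labile aryl trimethylsilyl ethers (MeOH/CH2Cl2, trace AcOH, 0 °C) gives the naphthalene-1,4-diol F6. Ag2O oxidises F6 to 15.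

**Step 13.**
- **Risk:** Deprotonation of the activated acid at C2 would let the skipped Z-diene migrate into conjugation or lose its geometry. Acylation of a phenolic oxygen is a lesser risk.
- **Fallback:** It sets out from 17, uses 16, and comes back at 23. The diene is completed only after the ester bond exists, under neutral conditions.
  - Iodination of 17 (N-iodosuccinimide, catalytic AgNO3, acetone) gives 4-iodobut-3-yn-1-ol F7.
  - Diimide reduction (2-nitrobenzenesulfonylhydrazide, Et3N) gives (Z)-4-iodobut-3-en-1-ol F8.
  - Oxidation as in step 12 gives (Z)-4-iodobut-3-enoic acid F9. Its C2 methylene is activated by one alkene only and gains little from double-bond migration.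
  - Steglich esterification of F9 with 16 gives shikonin (Z)-4-iodobut-3-enoate F10.
  - Stille coupling of F10 with commercial tributyl(prop-1-en-2-yl)stannane (PdCl2(MeCN)2, DMF, rt, dark) should form C4–C5 with retention of the Z geometry and give 23.

Further compounds
F1 | step 6 | 2,5-bis(trimethylsilyloxy)furan | C[Si](C)(C)Oc1ccc(O[Si](C)(C)C)o1
F2 | step 6 | oxygen-bridged cycloadduct of 8 and F1 (one diastereomer drawn) | C[Si](C)(C)O[C@]12C=C[C@](O[Si](C)(C)C)(O1)[C@H]1C(=O)C=C([C@@H](CC=C(C)C)O[Si](C)(C)C(C)(C)C)C(=O)[C@@H]21
F3 | step 6 | (R)-1'-O-(tert-butyldimethylsilyl)shikonin | CC(C)(C)[Si](C)(C)O[C@H](CC=C(C)C)C1=CC(=O)c2c(O)ccc(O)c2C1=O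
F4 | step 8 | ethano-bridged 1,4-bis(trimethylsilyloxy)arene (one diastereomer drawn) | CC(C)(C)[Si](C)(C)O[C@]12C=C[C@](O[Si](C)(C)C(C)(C)C)(CC1)c1c(O[Si](C)(C)C)cc([C@@H](CC=C(C)C)O[Si](C)(C)C(C)(C)C)c(O[Si](C)(C)C)c21
F5 | step 8 | 2-[(R)-1-(tert-butyldimethylsilyloxy)-4-methylpent-3-enyl]-1,4-bis(trimethylsilyloxy)-5,8-bis(tert-butyldimethylsilyloxy)naphthalene | CC(C)(C)[Si](C)(C)O[C@H](CC=C(C)C)c1cc(O[Si](C)(C)C)c2c(O[Si](C)(C)C(C)(C)C)ccc(O[Si](C)(C)C(C)(C)C)c2c1O[Si](C)(C)C
F6 | step 8 | 2-[(R)-1-(tert-butyldimethylsilyloxy)-4-methylpent-3-enyl]-5,8-bis(tert-butyldimethylsilyloxy)naphthalene-1,4-diol | CC(C)(C)[Si](C)(C)O[C@H](CC=C(C)C)c1cc(O)c2c(O[Si](C)(C)C(C)(C)C)ccc(O[Si](C)(C)C(C)(C)C)c2c1O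
F7 | step 13 | 4-iodobut-3-yn-1-ol | OCCC#CI
F8 | step 13 | (Z)-4-iodobut-3-en-1-ol | OCC/C=C\I
F9 | step 13 | (Z)-4-iodobut-3-enoic acid | OC(=O)C/C=C\I
F10 | step 13 | shikonin (Z)-4-iodobut-3-enoate | I/C=C\CC(=O)O[C@H](CC=C(C)C)C1=CC(=O)c2c(O)ccc(O)c2C1=O
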